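**Retrosynthetic overview**

1. Target 19 is a longipin-2-en-1-one 7,9-diester (numbering in the remarks). Going backwards: C2=C3 comes from dehydrogenation of the C1 ketone (18), the C7 methacrylate from acylation (16), the C9 isobutyrate and the C7 carbinol together from an Evans–Tishchenko reduction of β-hydroxy ketone 14, and the C9 oxygen from catalyst-controlled borylation/oxidation of enedione 12.
2. Key disconnection: in 12 the bonds C10–C11 (closing bond of the cyclobutane) and C8–C9 (closing bond of ring B) are cut together. This leads to monocyclic 9, a cyclohexanone silyl enol ether (C1=C11) carrying an aldehyde methyl enol ether (C9=C10) on C4 and, cis to it, a methyl ketone arm (C6, C7, C8) on C5.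
3. Feature that allows it: the C1 carbonyl and the C9 oxygen are 1,4 through C11–C10, so C11 and C10 are both enol β-carbons and can be joined by a two-electron oxidation; C7(=O) and C9 are 1,3 (aldol pattern). On ring A the axial C10 on C4 sits 1,3 over C11 once the tert-alkyl arm on C5 is equatorial.
4. 9 comes from one catalytic asymmetric Diels–Alder reaction (diene 4 + enone 5; sets C3, C4, C5), a Wittig methoxymethylenation and conversion of a nitrile into the methyl ketone.
5. Ring order: ring A (step 4), then cyclobutane and ring B in the same flask (step 7).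

Key step: step 7

Remark on numbering: C1 = ketone carbon, C2=C3 (C3 bears CH3), C4, C5, C6 (gem-dimethyl), C7 (methacrylate), C8, C9 (isobutyrate), C10 (quaternary, CH3), C11. Cyclobutane = C4–C5–C11–C10; ring A = C1–C2–C3–C4–C5–C11; ring B = C5–C6–C7–C8–C9–C10–C11. "Longipinane" names this tricyclic skeleton with these locants; the same atom numbers are used for the monocyclic precursors.

Assumption: the enantiomer of the diphosphine (step 8) is taken to be the one that gives the configuration drawn; if the sense of induction is opposite, the mirror-image catalyst is used. For the oxazaborolidinium catalyst (step 4), whichever enantiomer gives 6 as drawn is meant. Compounds 7–9 are E/Z mixtures at the methyl enol ether; both isomers converge in step 7.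

**Route**

Step 1
Reactants: 1 2-methylpropanenitrile
Product: 2 2,2-dimethyl-3-oxopropanenitrile
Conditions: LiN(i-Pr)2, THF, −78 °C; transferred into HCO2Et (3 equiv), THF, −78 °C; AcOH
Reagents that add atoms: ethyl formate, CCOC=O
Why: C-formylation of the α-lithiated nitrile by the formate ester; inverse addition at −78 °C keeps the tetrahedral adduct intact until the acid quench, so the non-enolizable aldehyde should not add a second nitrile anion, and no stereocenter is formed.

Step 2
Reactants: 2 2,2-dimethyl-3-oxopropanenitrile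
Product: 3 (3E)-2,2-dimethyl-5-oxohex-3-enenitrile
Conditions: Ph3P=CHC(O)CH3, toluene, 90 °C
Reagents that add atoms: 1-(triphenyl-λ5-phosphanylidene)propan-2-one, CC(=O)C=P(c1ccccc1)(c1ccccc1)c1ccccc1
Why: Wittig olefination with a carbonyl-stabilized ylide should give the (E)-enone, and the aldehyde has no α-hydrogen for side reactions.

Step 3
Reactants: 3 (3E)-2,2-dimethyl-5-oxohex-3-enenitrile
Product: 4 (3E)-2,2-dimethyl-5-{[tri(propan-2-yl)silyl]oxy}hexa-3,5-dienenitrile
Conditions: i-Pr3SiOSO2CF3, Et3N, CH2Cl2, 0 °C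
Reagents that add atoms: tri(propan-2-yl)silyl trifluoromethanesulfonate, CC(C)[Si](C(C)C)(C(C)C)OS(=O)(=O)C(F)(F)F
Why: Soft enolization (O-silylation, then deprotonation by the amine); the acetyl CH3 is the only enolizable position because the γ-carbon is quaternary, so the 2-silyloxy diene should form regiospecifically with the (E)-alkene unchanged.

Step 4
Reactants: 4 (3E)-2,2-dimethyl-5-{[tri(propan-2-yl)silyl]oxy}hexa-3,5-dienenitrile; 5 (3E)-pent-3-en-2-one
Product: 6 2-[(1R,5R,6S)-6-acetyl-5-methyl-3-{[tri(propan-2-yl)silyl]oxy}cyclohex-2-en-1-yl]-2-methylpropanenitrile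
Conditions: 1-(2-methylphenyl)-3,3-diphenyltetrahydro-1H,3H-pyrrolo[1,2-c][1,3,2]oxazaborole (20 mol %, using the enantiomer that gives the (1R,5R,6S) adduct), HN(SO2CF3)2 (20 mol %), CH2Cl2, −78 to −40 °C
Reagents that add atoms: none
Why: Lewis acid-catalyzed Diels–Alder reaction in which the 2-silyloxy and 4-alkyl donors of the diene both place the acetyl-bearing carbon next to the substituted diene terminus, the endo transition state puts acetyl (C4) cis to the tert-alkyl group (C5), the (E)-enone puts the C3 methyl trans to acetyl, and the chiral oxazaborolidinium shields one enone face to set the absolute configuration.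

Step 5
Reactants: 6 2-[(1R,5R,6S)-6-acetyl-5-methyl-3-{[tri(propan-2-yl)silyl]oxy}cyclohex-2-en-1-yl]-2-methylpropanenitrile
Product: 7 2-[(1S,5R,6S)-6-(1-methoxyprop-1-en-2-yl)-5-methyl-3-{[tri(propan-2-yl)silyl]oxy}cyclohex-2-en-1-yl]-2-methylpropanenitrile
Conditions: [Ph3PCH2OCH3]Cl, KN(SiMe3)2, THF, −78 to 0 °C
Reagents that add atoms: (methoxymethyl)triphenylphosphonium chloride, COC[P+](c1ccccc1)(c1ccccc1)c1ccccc1.[Cl-]
Why: Wittig methoxymethylenation of the only ketone gives the aldehyde enol ether (C9=C10); the silyl enol ether and the tertiary nitrile are inert, enolization toward the hindered C4 methine is slow at this temperature so C4 should keep its configuration, and the E/Z mixture is of no consequence.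

Step 6
Reactants: 7 2-[(1S,5R,6S)-6-(1-methoxyprop-1-en-2-yl)-5-methyl-3-{[tri(propan-2-yl)silyl]oxy}cyclohex-2-en-1-yl]-2-methylpropanenitrile
Product: 9 3-[(1S,5R,6S)-6-(1-methoxyprop-1-en-2-yl)-5-methyl-3-{[tri(propan-2-yl)silyl]oxy}cyclohex-2-en-1-yl]-3-methylbutan-2-one, via N-lithio ketimine 8 (not isolated)
Conditions: CH3Li, Et2O, 0 °C to rt; then sat. aq NH4Cl, THF, rt
Reagents that add atoms: methyllithium, [Li]C; water, O
Why: Organolithium addition to a nitrile stops at the N-lithio ketimine, which the weakly acidic aqueous work-up should hydrolyse to the methyl ketone while the bulky silyl enol ether and the methyl enol ether survive; no stereocenter is formed.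

Step 7
Reactants: 9 3-[(1S,5R,6S)-6-(1-methoxyprop-1-en-2-yl)-5-methyl-3-{[tri(propan-2-yl)silyl]oxy}cyclohex-2-en-1-yl]-3-methylbutan-2-one
Product: 12 (3R,4S,5S,10R,11R)-longipin-8-ene-1,7-dione, via keto aldehyde 10 (not isolated), via hydroxy diketone 11 (not isolated)
Conditions: (NH4)2Ce(NO3)6 (2.2 equiv), NaHCO3, MeCN/H2O 10:1, −30 °C, 0.005 M; then KOH, MeOH, 50 °C, same flask
Reagents that add atoms: none
Why: Proposed new method: tetravalent cerium removes one electron from one of the two enol ethers of 9, the radical cation is attacked at its oxygen-free carbon by the nucleophilic carbon of the other enol ether (C11 and C10 are both enol β-carbons, so either polarity gives the same C10–C11 bond), a second electron transfer with loss of the silyl group and of methanol leaves keto aldehyde 10, and hydroxide then closes C8–C9 by aldol condensation of the side-chain methyl ketone through 11; the closest known reaction types are the oxidative cross-coupling of silyl enol ethers with enol ethers to 1,4-dicarbonyl compounds by (NH4)2Ce(NO3)6 or Cu(OSO2CF3)2, the oxidative cyclization of unsaturated silyl enol ethers, and 4-exo-trig closures of α-carbonyl radicals onto enamides that succeed because the heteroatom-stabilized product radical is oxidized at once, but a four-membered ring has not been closed in this way. The cyclobutane closes 4-exo-trig between the axial C10 on C4 and C11 of ring A, and ring B closes 7-exo-trig (enolexo aldol) followed by E1cB loss of water. C11 is fixed by the cis bridge to C4; C10 is set by allylic 1,3-strain in the enol ether (C9 eclipses C4–H, so the formyl group ends anti to ring A beside the side chain and the methyl over ring A); C3, C4 and C5 come from 6 and C9 is not yet stereogenic. The step needs C–C coupling at C10/C11 to outrun desilylation or enone formation from the radical cation and any bonding to the side chain: the equatorial tert-alkyl arm on C5 locks the C4 substituent axial over C11, the side chain is a plain ketone that is neither oxidized nor enolized in the first stage, and in 10 only the methyl ketone enolate can reach the non-enolizable, outward-pointing formyl group.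

Step 8
Reactants: 12 (3R,4S,5S,10R,11R)-longipin-8-ene-1,7-dione
Product: 14 (3R,4S,5S,9R,10R,11R)-9-hydroxylongipinane-1,7-dione, via pinacol boronate 13 (not isolated)
Conditions: CuCl (5 mol %), NaOC(CH3)3 (10 mol %), (R)-1-[(S)-2-(diphenylphosphino)ferrocenyl]ethyldicyclohexylphosphine (6 mol %), B2pin2, MeOH, THF, rt; then NaBO3·4H2O, THF/H2O, rt
Reagents that add atoms: sodium perborate, [Na+].[Na+].O[B-]1(O)OO[B-](O)(O)OO1
Why: Copper-catalysed asymmetric conjugate borylation (a monovalent copper boryl adds to C9 of the cycloheptenone, methanol protonates the enolate) followed by stereoretentive C–B oxidation; C9 is set by the chiral diphosphine because the enone, flanked by the two quaternary carbons C6 and C10, has almost no facial bias of its own, and the saturated C1 ketone does not react.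

Step 9
Reactants: 14 (3R,4S,5S,9R,10R,11R)-9-hydroxylongipinane-1,7-dione; 15 2-methylpropanal
Product: 16 (3R,4S,5S,7R,9R,10R,11R)-7-hydroxy-1-oxolongipinan-9-yl 2-methylpropanoate
Conditions: SmI2 (30 mol %), THF, −10 °C
Reagents that add atoms: none
Why: Evans–Tishchenko reduction: the C9 hemiacetal alkoxide formed with the aldehyde on trivalent samarium delivers hydride to C7 through a six-membered chair transition state, which places the new C7 hydroxyl anti (trans) to the C9 oxygen and leaves C9 as its isobutyrate, while the C1 ketone is 1,4 to the hydroxyl and out of reach.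

Step 10
Reactants: 16 (3R,4S,5S,7R,9R,10R,11R)-7-hydroxy-1-oxolongipinan-9-yl 2-methylpropanoate; 17 2-methylprop-2-enoyl chloride
Product: 18 (3R,4S,5S,7R,9R,10R,11R)-9-(2-methylpropanoyloxy)-1-oxolongipinan-7-yl 2-methylprop-2-enoate
Conditions: Et3N, 4-(dimethylamino)pyridine (cat.), CH2Cl2, 0 °C to rt
Reagents that add atoms: none
Why: Acylation of the hindered secondary alcohol through the acylpyridinium ion; no stereocenter is touched, and acyl migration from O9 is not expected because O7 and O9 lie on opposite faces of ring B.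

Step 11
Reactants: 18 (3R,4S,5S,7R,9R,10R,11R)-9-(2-methylpropanoyloxy)-1-oxolongipinan-7-yl 2-methylprop-2-enoate
Product: 19 (4R,5S,7R,9R,10R,11R)-9-(2-methylpropanoyloxy)-1-oxolongipin-2-en-7-yl 2-methylprop-2-enoate
Conditions: 2-iodoxybenzoic acid (IBX, 2.5 equiv), DMSO/toluene, 70 °C
Reagents that add atoms: none
Why: IBX dehydrogenation of a ketone to its enone; C11 is a bridgehead and cannot enolize, so unsaturation can only enter at C2–C3, which removes the C3 stereocenter, and the two esters are inert to the reagent.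

**Compound list**

1 | 2-methylpropanenitrile (isobutyronitrile) | CC(C)C#N | starting material
2 | 2,2-dimethyl-3-oxopropanenitrile | CC(C)(C=O)C#N | intermediate
3 | (3E)-2,2-dimethyl-5-oxohex-3-enenitrile | CC(=O)/C=C/C(C)(C)C#N | intermediate
4 | (3E)-2,2-dimethyl-5-{[tri(propan-2-yl)silyl]oxy}hexa-3,5-dienenitrile | C=C(O[Si](C(C)C)(C(C)C)C(C)C)/C=C/C(C)(C)C#N | intermediate
5 | (3E)-pent-3-en-2-one | C/C=C/C(C)=O | starting material
6 | 2-[(1R,5R,6S)-6-acetyl-5-methyl-3-{[tri(propan-2-yl)silyl]oxy}cyclohex-2-en-1-yl]-2-methylpropanenitrile (acetyl cis to the cyano-bearing group, methyl trans to acetyl) | CC(=O)[C@H]1[C@H](C)CC(O[Si](C(C)C)(C(C)C)C(C)C)=C[C@H]1C(C)(C)C#N | intermediate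
7 | 2-[(1S,5R,6S)-6-(1-methoxyprop-1-en-2-yl)-5-methyl-3-{[tri(propan-2-yl)silyl]oxy}cyclohex-2-en-1-yl]-2-methylpropanenitrile (E/Z mixture; ring configuration as in 6) | COC=C(C)[C@H]1[C@H](C)CC(O[Si](C(C)C)(C(C)C)C(C)C)=C[C@H]1C(C)(C)C#N | intermediate
8 | N-lithio ketimine formed from the nitrile of 7 (lithium salt of the imine of 9) | COC=C(C)[C@H]1[C@H](C)CC(O[Si](C(C)C)(C(C)C)C(C)C)=C[C@H]1C(C)(C)C(C)=N[Li] | intermediate
9 | 3-[(1S,5R,6S)-6-(1-methoxyprop-1-en-2-yl)-5-methyl-3-{[tri(propan-2-yl)silyl]oxy}cyclohex-2-en-1-yl]-3-methylbutan-2-one (E/Z mixture) | COC=C(C)[C@H]1[C@H](C)CC(O[Si](C(C)C)(C(C)C)C(C)C)=C[C@H]1C(C)(C)C(C)=O | intermediate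
10 | (1R,4R,5S,6R,7S)-4,6-dimethyl-7-(2-methyl-3-oxobutan-2-yl)-2-oxobicyclo[3.1.1]heptane-6-carbaldehyde | O=C[C@@]1(C)[C@@H]2C(=O)C[C@@H](C)[C@H]1[C@@H]2C(C)(C)C(C)=O | intermediate
11 | (3R,4S,5S,10R,11R)-9-hydroxylongipinane-1,7-dione, both C9 epimers | O=C1CC(O)[C@@]2(C)[C@@H]3C(=O)C[C@@H](C)[C@H]2[C@@H]3C1(C)C | intermediate
12 | (3R,4S,5S,10R,11R)-longipin-8-ene-1,7-dione | O=C1C=C[C@@]2(C)[C@@H]3C(=O)C[C@@H](C)[C@H]2[C@@H]3C1(C)C | intermediate
13 | (3R,4S,5S,9R,10R,11R)-9-(4,4,5,5-tetramethyl-1,3,2-dioxaborolan-2-yl)longipinane-1,7-dione | O=C1C[C@@H](B4OC(C)(C)C(C)(C)O4)[C@@]2(C)[C@@H]3C(=O)C[C@@H](C)[C@H]2[C@@H]3C1(C)C | intermediate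
14 | (3R,4S,5S,9R,10R,11R)-9-hydroxylongipinane-1,7-dione | O=C1C[C@@H](O)[C@@]2(C)[C@@H]3C(=O)C[C@@H](C)[C@H]2[C@@H]3C1(C)C | intermediate
15 | 2-methylpropanal (isobutyraldehyde) | CC(C)C=O | starting material
16 | (3R,4S,5S,7R,9R,10R,11R)-7-hydroxy-1-oxolongipinan-9-yl 2-methylpropanoate | O[C@@H]1C[C@@H](OC(=O)C(C)C)[C@@]2(C)[C@@H]3C(=O)C[C@@H](C)[C@H]2[C@@H]3C1(C)C | intermediate
17 | 2-methylprop-2-enoyl chloride (methacryloyl chloride) | C=C(C)C(Cl)=O | starting material
18 | (3R,4S,5S,7R,9R,10R,11R)-9-(2-methylpropanoyloxy)-1-oxolongipinan-7-yl 2-methylprop-2-enoate | C=C(C)C(=O)O[C@@H]1C[C@@H](OC(=O)C(C)C)[C@@]2(C)[C@@H]3C(=O)C[C@@H](C)[C@H]2[C@@H]3C1(C)C | intermediate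
19 | (4R,5S,7R,9R,10R,11R)-9-(2-methylpropanoyloxy)-1-oxolongipin-2-en-7-yl 2-methylprop-2-enoate | C=C(C)C(=O)O[C@@H]1C[C@@H](OC(=O)C(C)C)[C@@]2(C)[C@@H]3C(=O)C=C(C)[C@H]2[C@@H]3C1(C)C | target

**Step count and risks**

Total step count: 11. Longest linear sequence: 11 steps (1 to 19); compounds 5, 15 and 17 are bought.

Steps most likely to fail:

1. Step 7 (Proposed new method). The radical cation may be desilylated or over-oxidized (enone or α-nitrate formation), or attacked by the side-chain carbonyl oxygen, faster than it closes the strained four-membered ring. The enol ether may also react through the other rotamer, which places the formyl group over ring A where the aldol cannot follow. Fallback with known chemistry, from 9 back to 12: oxalic acid on wet silica gel in CH2Cl2 should hydrolyse only the methyl enol ether and give 2-[6-methyl-2-(2-methyl-3-oxobutan-2-yl)-4-{[tri(propan-2-yl)silyl]oxy}cyclohex-3-en-1-yl]propanal F1. N-Bromosuccinimide (NaHCO3, THF, −78 °C) then converts the silyl enol ether into 2-[3-bromo-6-methyl-2-(2-methyl-3-oxobutan-2-yl)-4-oxocyclohexyl]propanal F2. KOC(CH3)3 in (CH3)3COH/THF generates the aldehyde enolate, whose intramolecular C-alkylation at C11 (4-exo-tet, the enolate-alkylation mode by which bicyclo[3.1.1]heptan-2-ones are closed) should give 10; KOH in MeOH at 50 °C takes 10 through 11 to 12.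

2. Step 4. The β-substituted enone may react too slowly with the hindered diene, silyl transfer with open-chain conjugate addition may replace cycloaddition, or endo and facial selectivity may be insufficient. Fallback, from 4 back to 6: Diels–Alder reaction of 4 with (E)-3-(but-2-enoyl)-1,3-oxazolidin-2-one under Cu(SbF6)2 and (S,S)-2,2'-(propane-2,2-diyl)bis(4-tert-butyl-4,5-dihydro-1,3-oxazole) (a chelating dienophile on a divalent copper Lewis acid) should give the N-acyl oxazolidinone analogue of 6 F3. Al(CH3)3 with CH3NH(OCH3)·HCl turns it into the N-methoxy-N-methylamide analogue of 6 F4, and CH3MgBr in THF at −20 °C (the tertiary nitrile reacts more slowly) gives 6.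

3. Step 11. Dehydrogenation may be incomplete or unselective: the C3 hydrogen lies on the face shielded by the C10 methyl bridge, which disfavours any syn-elimination pathway, and the methacrylate may suffer at 70 °C. Fallback, from 16 back to 19: PhN(CH3)3Br3 in THF at 0 °C brominates C2 of the only ketone from the face away from the C10 bridge and gives (3S,4R,5S,7R,9R,10R,11R)-2-bromo-7-hydroxy-1-oxolongipinan-9-yl 2-methylpropanoate F5. Li2CO3 and LiBr in DMF at 110 °C effect anti elimination with the C3 hydrogen to give (4R,5S,7R,9R,10R,11R)-7-hydroxy-1-oxolongipin-2-en-9-yl 2-methylpropanoate F6, and acylation with 17 under the conditions of step 10 gives 19.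

**Further compounds**

F1 | step 7 | 2-[6-methyl-2-(2-methyl-3-oxobutan-2-yl)-4-{[tri(propan-2-yl)silyl]oxy}cyclohex-3-en-1-yl]propanal (ring configuration as in 9, both epimers at the aldehyde α-carbon) | O=CC(C)[C@H]1[C@H](C)CC(O[Si](C(C)C)(C(C)C)C(C)C)=C[C@H]1C(C)(C)C(C)=O
F2 | step 7 | 2-[3-bromo-6-methyl-2-(2-methyl-3-oxobutan-2-yl)-4-oxocyclohexyl]propanal (ring configuration as in 9, epimers at the bromine-bearing and aldehyde α-carbons) | O=CC(C)[C@H]1[C@H](C)CC(=O)C(Br)[C@H]1C(C)(C)C(C)=O
F3 | step 4 | N-acyl oxazolidinone analogue of 6: 2-methyl-2-[(1R,5R,6S)-5-methyl-6-(2-oxo-1,3-oxazolidine-3-carbonyl)-3-{[tri(propan-2-yl)silyl]oxy}cyclohex-2-en-1-yl]propanenitrile | O=C1OCCN1C(=O)[C@H]1[C@H](C)CC(O[Si](C(C)C)(C(C)C)C(C)C)=C[C@H]1C(C)(C)C#N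
F4 | step 4 | N-methoxy-N-methylamide analogue of 6: (1S,2R,6R)-6-(2-cyanopropan-2-yl)-N-methoxy-N,2-dimethyl-4-{[tri(propan-2-yl)silyl]oxy}cyclohex-4-ene-1-carboxamide | CON(C)C(=O)[C@H]1[C@H](C)CC(O[Si](C(C)C)(C(C)C)C(C)C)=C[C@H]1C(C)(C)C#N
F5 | step 11 | (3S,4R,5S,7R,9R,10R,11R)-2-bromo-7-hydroxy-1-oxolongipinan-9-yl 2-methylpropanoate (bromine anti to the C10 bridge) | O[C@@H]1C[C@@H](OC(=O)C(C)C)[C@@]2(C)[C@@H]3C(=O)[C@@H](Br)[C@@H](C)[C@H]2[C@@H]3C1(C)C
F6 | step 11 | (4R,5S,7R,9R,10R,11R)-7-hydroxy-1-oxolongipin-2-en-9-yl 2-methylpropanoate | O[C@@H]1C[C@@H](OC(=O)C(C)C)[C@@]2(C)[C@@H]3C(=O)C=C(C)[C@H]2[C@@H]3C1(C)C
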